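The methyl-bearing naphthalene ring (C1'–C4', C4a', C8a') is cut into a furan and an aryne. C1', C2' (with its methyl group), C3' and C4' with its oxygen are the four carbons and the ring oxygen of a 2-aryl-3-methylfuran. 3-Methoxybenzyne brings C4a'–C8a' and the C5' methoxy group. One flask forges C1'–C8a' and C4'–C4a' and closes the ring, and acid then converts the oxygen bridge into the C4' hydroxyl. The crowded C5–C1' axis therefore arises only after a small five-membered ring has been attached to C5. The precursor is the N-Cbz (1S,3S)-trans-6,8-dimethoxy-1,3-dimethyltetrahydroisoquinoline bearing a 3-methylfuran-2-yl group at C5.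

Key step: step 8

Assumption: the SMILES string defines only C1 and C3. Rotation about C5–C1' is hindered, so two atropisomeric diastereomers are expected; both fit the string, and they would be separated by chromatography at the N-Cbz tetramethyl ether stage if one is wanted.

Step 1
Reactants: 1 1-bromo-3,5-dimethoxybenzene; 2 tert-butyl (S)-4-methyl-1,2,3-oxathiazolidine-3-carboxylate 2,2-dioxide
Product: 5 tert-butyl (S)-[1-(3,5-dimethoxyphenyl)propan-2-yl]carbamate, via arylmagnesium bromide 3 (not isolated), via N-sulfamate magnesium salt 4 (not isolated)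
Conditions: Mg, THF, reflux; CuBr·SMe2 (10 mol %), 2, THF, −20 °C to 0 °C; then 10% aq citric acid, rt
Reagents that add atoms: none
Why: Copper-catalysed SN2 opening of a cyclic sulfamidate by an aryl Grignard reagent occurs at the primary CH2–O carbon, so the nitrogen-bearing stereocentre from the chiral pool is untouched and becomes C3 (S), and mild acid then hydrolyses the N-sulfamate without loss of Boc.

Step 2
Reactants: 5 tert-butyl (S)-[1-(3,5-dimethoxyphenyl)propan-2-yl]carbamate
Product: 7 (S)-N-[1-(3,5-dimethoxyphenyl)propan-2-yl]acetamide, via amine hydrochloride 6 (not isolated)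
Conditions: 4 M HCl in dioxane, rt; evaporate; Ac2O, Et3N, CH2Cl2, 0 °C to rt
Reagents that add atoms: acetic anhydride, CC(=O)OC(C)=O
Why: Acidolysis of the tert-butyl carbamate followed by N-acetylation is a routine protecting-group exchange that leaves the stereocentre alone and installs the two carbons that become C1 and its methyl group.

Step 3
Reactants: 7 (S)-N-[1-(3,5-dimethoxyphenyl)propan-2-yl]acetamide
Product: 8 (S)-6,8-dimethoxy-1,3-dimethyl-3,4-dihydroisoquinoline
Conditions: POCl3, MeCN, reflux; aq NaOH work-up
Reagents that add atoms: none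
Why: In this Bischler–Napieralski cyclodehydration the activated amide attacks a ring position ortho to one methoxy group and para to the other, and since the two candidate sites are equivalent by symmetry only the 6,8-dimethoxy pattern can form.

Step 4
Reactants: 8 (S)-6,8-dimethoxy-1,3-dimethyl-3,4-dihydroisoquinoline
Product: 9 (1S,3S)-6,8-dimethoxy-1,3-dimethyl-1,2,3,4-tetrahydroisoquinoline (trans)
Conditions: AlMe3, LiAlH4, THF, −78 °C to 0 °C; aqueous work-up
Reagents that add atoms: none
Why: In this Lewis-acid-modified hydride reduction of a cyclic imine, AlMe3 bound to nitrogen drives the C3 methyl group pseudoaxial, and pseudoaxial hydride attack on that half-chair delivers H to C1 on the face of the C3 methyl group, so C3 (S) sets C1 (S) with the methyl groups trans, whereas NaBH4 alone would favour cis.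

Step 5
Reactants: 9 (1S,3S)-6,8-dimethoxy-1,3-dimethyl-1,2,3,4-tetrahydroisoquinoline
Product: 10 benzyl (1S,3S)-6,8-dimethoxy-1,3-dimethyl-3,4-dihydroisoquinoline-2(1H)-carboxylate
Conditions: CbzCl, i-Pr2NEt, CH2Cl2, 0 °C to rt
Reagents that add atoms: benzyl chloroformate, O=C(Cl)OCc1ccccc1
Why: N-Acylation with a chloroformate removes the nucleophilicity of nitrogen, which would otherwise add to the aryne in step 8, and gives a carbamate that tolerates base, heat and dilute acid yet falls to hydrogenolysis.

Step 6
Reactants: 10 benzyl (1S,3S)-6,8-dimethoxy-1,3-dimethyl-3,4-dihydroisoquinoline-2(1H)-carboxylate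
Product: 11 benzyl (1S,3S)-5-bromo-6,8-dimethoxy-1,3-dimethyl-3,4-dihydroisoquinoline-2(1H)-carboxylate
Conditions: NBS (1.0 equiv), MeCN, −20 °C to 0 °C, dark
Reagents that add atoms: N-bromosuccinimide, O=C1CCC(=O)N1Br
Why: Electrophilic aromatic bromination should take C5, which is para to the C8 methoxy group and ortho to the C6 methoxy group, in preference to C7, which is wedged between two methoxy groups.

Step 7
Reactants: 11 benzyl (1S,3S)-5-bromo-6,8-dimethoxy-1,3-dimethyl-3,4-dihydroisoquinoline-2(1H)-carboxylate; 12 3-methyl-2-furoic acid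
Product: 13 benzyl (1S,3S)-6,8-dimethoxy-1,3-dimethyl-5-(3-methylfuran-2-yl)-3,4-dihydroisoquinoline-2(1H)-carboxylate
Conditions: 12 (2 equiv), Pd[P(t-Bu)3]2 (5–10 mol %), n-Bu4NCl·H2O, Cs2CO3, DMF, 170 °C (microwave, minutes)
Reagents that add atoms: none
Why: In this palladium-catalysed decarboxylative cross-coupling of a heteroaromatic 2-carboxylic acid with an aryl bromide, the carboxylate fixes the new bond at furan C2, the 3-methyl group blocks the competing C3 arylation, and the flat five-membered partner is small enough for the di-ortho-substituted arylpalladium bromide.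

Step 8
Reactants: 13 benzyl (1S,3S)-6,8-dimethoxy-1,3-dimethyl-5-(3-methylfuran-2-yl)-3,4-dihydroisoquinoline-2(1H)-carboxylate; 14 3-methoxy-2-(trimethylsilyl)phenyl trifluoromethanesulfonate
Product: 17 benzyl (1S,3S)-5-(4-hydroxy-5-methoxy-2-methylnaphthalen-1-yl)-6,8-dimethoxy-1,3-dimethyl-3,4-dihydroisoquinoline-2(1H)-carboxylate, via 3-methoxybenzyne 15 (not isolated), via oxygen-bridged cycloadduct 16 (not isolated)
Conditions: CsF (4 equiv), MeCN, rt, 14 (1.6 equiv) added in portions; only after 14 is consumed (a free naphthol would be O-arylated), MeOH and conc. aq HCl (excess over fluoride), rt to 40 °C, same flask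
Reagents that add atoms: none
Why: Fluoride removes the silyl group of 14 and triflate departs to give aryne 15, which adds suprafacially across furan C2 and C5 of 13 in a concerted but asynchronous Diels–Alder reaction, the standard fate of arynes with furans. The new six-membered carbocycle (C1'–C2'–C3'–C4'–C4a'–C8a') is thus closed by an intermolecular [4+2] cycloaddition that makes both bonds in one event and gives the 1,4-epoxy-1,4-dihydronaphthalene 16. Acid then protonates the bridge oxygen and breaks C1'–O, since the resulting cation is tertiary, allylic and flanked by two arenes, and loss of the C4' proton aromatises the ring with the oxygen kept on C4', which is the known epoxynaphthalene-to-naphthol isomerisation. The selectivity needed is orientational: the aryl-bearing furan carbon must join the aryne carbon meta to the methoxy group. That carbon is the more electrophilic aryne terminus, and bonding to it from furan C2 places developing charge on the methyl-bearing C3 and on the oxygen-stabilised C5, while the aryl group, held orthogonal by its two ortho substituents and the 3-methyl group, acts only as a σ-acceptor and would clash with the methoxy group in the opposite orientation. The two bridgehead centres of 16 vanish on aromatisation, so no stereocentre is created and only the uncontrolled C5–C1' axis remains.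

Step 9
Reactants: 17 benzyl (1S,3S)-5-(4-hydroxy-5-methoxy-2-methylnaphthalen-1-yl)-6,8-dimethoxy-1,3-dimethyl-3,4-dihydroisoquinoline-2(1H)-carboxylate
Product: 18 benzyl (1S,3S)-5-(4,5-dimethoxy-2-methylnaphthalen-1-yl)-6,8-dimethoxy-1,3-dimethyl-3,4-dihydroisoquinoline-2(1H)-carboxylate
Conditions: MeI, K2CO3, acetone, reflux
Reagents that add atoms: iodomethane, CI
Why: Williamson ether synthesis on the only acidic OH should proceed in hot acetone despite the peri hydrogen bond to the C5' methoxy group, and the carbamate nitrogen cannot be alkylated.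

Step 10
Reactants: 18 benzyl (1S,3S)-5-(4,5-dimethoxy-2-methylnaphthalen-1-yl)-6,8-dimethoxy-1,3-dimethyl-3,4-dihydroisoquinoline-2(1H)-carboxylate
Product: 19 (1S,3S)-5-(4,5-dimethoxy-2-methylnaphthalen-1-yl)-6,8-dimethoxy-1,3-dimethyl-1,2,3,4-tetrahydroisoquinoline (target)
Conditions: H2 (1 atm), 10% Pd/C, EtOH, rt
Reagents that add atoms: none
Why: Catalytic hydrogenolysis cleaves the benzyl–oxygen bond of the carbamate and the carbamic acid loses CO2, while the aryl methyl ethers, the naphthalene and the ring C1–N bond with its stereocentre are inert at ambient pressure and temperature.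

Compound list
1 | 1-bromo-3,5-dimethoxybenzene | COc1cc(Br)cc(OC)c1 | starting material
2 | tert-butyl (S)-4-methyl-1,2,3-oxathiazolidine-3-carboxylate 2,2-dioxide (commercial Boc-sulfamidate of L-alaninol) | C[C@H]1COS(=O)(=O)N1C(=O)OC(C)(C)C | starting material
3 | 3,5-dimethoxyphenylmagnesium bromide | COc1cc([Mg]Br)cc(OC)c1 | intermediate
4 | bromomagnesium (S)-N-Boc-N-[1-(3,5-dimethoxyphenyl)propan-2-yl]sulfamate | COc1cc(OC)cc(C[C@H](C)N(C(=O)OC(C)(C)C)S(=O)(=O)O[Mg]Br)c1 | intermediate
5 | tert-butyl (S)-[1-(3,5-dimethoxyphenyl)propan-2-yl]carbamate | COc1cc(OC)cc(C[C@H](C)NC(=O)OC(C)(C)C)c1 | intermediate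
6 | (S)-1-(3,5-dimethoxyphenyl)propan-2-amine hydrochloride | COc1cc(OC)cc(C[C@H](C)N)c1.Cl | intermediate
7 | (S)-N-[1-(3,5-dimethoxyphenyl)propan-2-yl]acetamide | COc1cc(OC)cc(C[C@H](C)NC(C)=O)c1 | intermediate
8 | (S)-6,8-dimethoxy-1,3-dimethyl-3,4-dihydroisoquinoline | COc1cc(OC)c2c(c1)C[C@H](C)N=C2C | intermediate
9 | (1S,3S)-6,8-dimethoxy-1,3-dimethyl-1,2,3,4-tetrahydroisoquinoline | COc1cc(OC)c2c(c1)C[C@H](C)N[C@H]2C | intermediate
10 | benzyl (1S,3S)-6,8-dimethoxy-1,3-dimethyl-3,4-dihydroisoquinoline-2(1H)-carboxylate | COc1cc(OC)c2c(c1)C[C@H](C)N(C(=O)OCc1ccccc1)[C@H]2C | intermediate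
11 | benzyl (1S,3S)-5-bromo-6,8-dimethoxy-1,3-dimethyl-3,4-dihydroisoquinoline-2(1H)-carboxylate | COc1cc(OC)c2c(c1Br)C[C@H](C)N(C(=O)OCc1ccccc1)[C@H]2C | intermediate
12 | 3-methyl-2-furoic acid | Cc1ccoc1C(=O)O | starting material
13 | benzyl (1S,3S)-6,8-dimethoxy-1,3-dimethyl-5-(3-methylfuran-2-yl)-3,4-dihydroisoquinoline-2(1H)-carboxylate | COc1cc(OC)c2c(c1-c1occc1C)C[C@H](C)N(C(=O)OCc1ccccc1)[C@H]2C | intermediate
14 | 3-methoxy-2-(trimethylsilyl)phenyl trifluoromethanesulfonate | COc1cccc(OS(=O)(=O)C(F)(F)F)c1[Si](C)(C)C | starting material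
15 | 3-methoxybenzyne | COC1=CC=CC#C1 | intermediate
16 | N-Cbz 5-(5-methoxy-2-methyl-1,4-epoxy-1,4-dihydronaphthalen-1-yl) adduct, both bridgehead configurations | COc1cc(OC)c2c(c1C34OC(C=C3C)c5c(OC)cccc45)C[C@H](C)N(C(=O)OCc1ccccc1)[C@H]2C | intermediate
17 | benzyl (1S,3S)-5-(4-hydroxy-5-methoxy-2-methylnaphthalen-1-yl)-6,8-dimethoxy-1,3-dimethyl-3,4-dihydroisoquinoline-2(1H)-carboxylate | COc1cc(OC)c2c(c1-c1c(C)cc(O)c3c(OC)cccc13)C[C@H](C)N(C(=O)OCc1ccccc1)[C@H]2C | intermediate
18 | benzyl (1S,3S)-5-(4,5-dimethoxy-2-methylnaphthalen-1-yl)-6,8-dimethoxy-1,3-dimethyl-3,4-dihydroisoquinoline-2(1H)-carboxylate | COc1cc(OC)c2c(c1-c1c(C)cc(OC)c3c(OC)cccc13)C[C@H](C)N(C(=O)OCc1ccccc1)[C@H]2C | intermediate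
19 | (1S,3S)-5-(4,5-dimethoxy-2-methylnaphthalen-1-yl)-6,8-dimethoxy-1,3-dimethyl-1,2,3,4-tetrahydroisoquinoline | COc1cc(OC)c2c(c1-c1c(C)cc(OC)c3c(OC)cccc13)C[C@H](C)N[C@H]2C | target

Total step count: 10. Longest linear sequence: 10 steps (1 or 2 to 19). Compounds 12 and 14 enter as purchased.

Steps most likely to fail

**Step 8.**
- Orientation: the cycloaddition may take the wrong orientation, because bonding can run ahead from the unhindered furan C5 to the more electrophilic aryne carbon.
- Acid stage: ionisation of the C4'–O bond is helped by the adjacent methoxy-bearing ring and by the C2' methyl group. It may compete and lead to aryl migration in place of aromatisation.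
- Built-in safeguard: methanol is present in the acid stage for this reason. It can capture a C4' cation reversibly, and the captured material can still lose water through the C1' cation and aromatise to the C4' methyl ether 18, which step 9 makes in any case.
- Fallback, from 13 back to 18: the furan is kept, but an electropositive boron substituent rather than bulk steers the aryne. Commercial 2,6-diiodophenol is deprotonated with MeMgCl, exchanged at one iodine with i-PrMgCl·LiCl and quenched with 2-isopropoxy-4,4,5,5-tetramethyl-1,3,2-dioxaborolane to give 2-iodo-6-(pinacolboryl)phenol F1. Tf2O/pyridine converts it into the aryl triflate F2. i-PrMgCl·LiCl at −78 °C in the presence of 13 releases 3-(pinacolboryl)benzyne F3. In 3-borylarynes the carbon next to boron is the electrophilic one, and their Diels–Alder reactions with 2-substituted furans are known to place the furan substituent away from boron. Polar and steric effects then point the same way, and the boryl-substituted oxygen-bridged adduct F4 should form with the aryl group distal. Boron is a π-acceptor and lends no help to C4'–O ionisation, so acid should open F4 through the C1' cation to the 5'-boryl-4'-naphthol F5. NaBO3 in aqueous THF oxidises C–B to C–O to give the 4',5'-naphthalenediol F6. Excess MeI/K2CO3 then methylates both hydroxyl groups to reach 18.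

**Step 7.**
- Palladation with loss of CO2 may be too slow at the di-ortho-substituted, electron-rich arylpalladium centre. Protodecarboxylation of 12 and reduction of the C–Br bond would then take over.
- The carbamate may also suffer at 170 °C.
- Fallback, from 11 back to 13: a Negishi coupling at moderate temperature. Commercial 3-methylfuran is brominated at C2 with NBS to 2-bromo-3-methylfuran F7. Bromine–lithium exchange with n-BuLi at −78 °C gives 3-methyl-2-furyllithium F8, and ZnCl2 gives (3-methylfuran-2-yl)zinc chloride F9. This couples with 11 under Pd2(dba)3/SPhos in THF at 60 °C, a catalyst system known to join hindered aryl bromides to heteroarylzinc halides in the presence of carbamates.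

**Step 4.**
- Facial selectivity of hydride delivery may be poor if complexation by AlMe3 is incomplete, which would erode the trans relationship.
- Fallback, from 6 back to 9: C1 is set in a ring closure rather than in a reduction. Reductive amination of 6 with benzaldehyde, Et3N and NaBH(OAc)3 gives (S)-N-benzyl-1-(3,5-dimethoxyphenyl)propan-2-amine F10. Pictet–Spengler cyclisation with acetaldehyde and TFA passes through an N-benzyl iminium ion. Allylic strain there and the peri C8 methoxy group place the C1 methyl group pseudoaxial and anti to the C3 methyl group, which is the known 1,3-trans preference of N-benzyl Pictet–Spengler reactions. This gives the trans N-benzyl tetrahydroisoquinoline F11, and hydrogenolysis over Pd(OH)2/C returns 9.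

Further compounds
F1 | step 8 | 2-iodo-6-(4,4,5,5-tetramethyl-1,3,2-dioxaborolan-2-yl)phenol | CC1(C)OB(OC1(C)C)c1cccc(I)c1O
F2 | step 8 | 2-iodo-6-(4,4,5,5-tetramethyl-1,3,2-dioxaborolan-2-yl)phenyl trifluoromethanesulfonate | CC1(C)OB(OC1(C)C)c1cccc(I)c1OS(=O)(=O)C(F)(F)F
F3 | step 8 | 3-(4,4,5,5-tetramethyl-1,3,2-dioxaborolan-2-yl)benzyne | CC1(C)OB(OC1(C)C)C1=CC=CC#C1
F4 | step 8 | N-Cbz 5-(5-pinacolboryl-2-methyl-1,4-epoxy-1,4-dihydronaphthalen-1-yl) adduct | COc1cc(OC)c2c(c1C34OC(C=C3C)c5c(B6OC(C)(C)C(C)(C)O6)cccc45)C[C@H](C)N(C(=O)OCc1ccccc1)[C@H]2C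
F5 | step 8 | N-Cbz 5-(4-hydroxy-2-methyl-5-pinacolborylnaphthalen-1-yl) biaryl | COc1cc(OC)c2c(c1-c1c(C)cc(O)c3c(B4OC(C)(C)C(C)(C)O4)cccc13)C[C@H](C)N(C(=O)OCc1ccccc1)[C@H]2C
F6 | step 8 | N-Cbz 5-(4,5-dihydroxy-2-methylnaphthalen-1-yl) biaryl | COc1cc(OC)c2c(c1-c1c(C)cc(O)c3c(O)cccc13)C[C@H](C)N(C(=O)OCc1ccccc1)[C@H]2C
F7 | step 7 | 2-bromo-3-methylfuran | Cc1ccoc1Br
F8 | step 7 | 3-methyl-2-furyllithium | Cc1ccoc1[Li]
F9 | step 7 | (3-methylfuran-2-yl)zinc chloride | Cc1ccoc1[Zn]Cl
F10 | step 4 | (S)-N-benzyl-1-(3,5-dimethoxyphenyl)propan-2-amine | COc1cc(OC)cc(C[C@H](C)NCc2ccccc2)c1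
F11 | step 4 | (1S,3S)-2-benzyl-6,8-dimethoxy-1,3-dimethyl-1,2,3,4-tetrahydroisoquinoline | COc1cc(OC)c2c(c1)C[C@H](C)N(Cc1ccccc1)[C@H]2C
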